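Everything rests on cutting the O1–C2 bond of the oxolane (ring atoms O1, C2, C3, C4, C5). The feature exploited is the fully substituted C2, which holds O1, a methyl group and the bromovinyl carbon, i.e. a masked α-alkoxy aldehyde; this is what contraction of a six-membered cyclic enol ether leaves behind. In a single operation PhI(OH)OTs in methanol iodinates the enol ether of a 5-methyl-3,4-dihydro-2H-pyran, moves the ring oxygen onto the methyl-bearing carbon, closes the five-membered ring, fixes the quaternary stereocentre and frees the aldehyde carbon as a dimethyl acetal. The precursor is the 2,4-trans dihydropyran carrying the complete bromo-chloro side chain at C2 and a triisopropylsilyl ether at C4.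

Key step: step 12

Remark: the target is read as (2S,3S,5S)-5-[(2S)-2-bromo-1-chloropropan-2-yl]-2-[(E)-2-bromoethenyl]-3-chloro-2-methyloxolane, with bromovinyl group, C3 chlorine and C5 side chain on one face of the ring. Compounds 21 and 23 fit this after inversion at C3; the R/S change at C2 between 23 and 26 is a change of CIP priorities only. Pyran locants are O1, C2 (side chain), C3, C4 (silyloxy), C5 (methyl), C6.

Step 1
Reactants: 1 3,3-diethoxypropan-1-ol; 2 ethyl 2-(triphenylphosphoranylidene)propanoate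
Product: 4 ethyl (2E)-5,5-diethoxy-2-methylpent-2-enoate, via 3,3-diethoxypropanal 3 (not isolated)
Conditions: Dess–Martin periodinane, pyridine, CH2Cl2, 0 °C; then 2, rt
Reagents that add atoms: none
Why: Buffered periodinane oxidation gives the elimination-prone β,β-dialkoxy aldehyde 3, which the stabilised α-methyl ylide traps in the same flask (Wittig olefination) and should convert into the (E)-trisubstituted enoate.

Step 2
Reactants: 4 ethyl (2E)-5,5-diethoxy-2-methylpent-2-enoate
Product: 5 (2E)-5,5-diethoxy-2-methylpent-2-en-1-ol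
Conditions: iBu2AlH, CH2Cl2, −78 °C; aq. KNaC4H4O6
Reagents that add atoms: none
Why: Low-temperature hydride reduction of the conjugated ester is a clean 1,2-reduction that leaves the acetal and the alkene geometry untouched.

Step 3
Reactants: 5 (2E)-5,5-diethoxy-2-methylpent-2-en-1-ol
Product: 6 [(2S,3S)-3-(2,2-diethoxyethyl)-2-methyloxiran-2-yl]methanol
Conditions: Ti(OiPr)4 (cat.), L-(+)-diethyl tartrate (cat.), tBuOOH, 4 Å molecular sieves, CH2Cl2, −20 °C
Reagents that add atoms: tert-butyl hydroperoxide, CC(C)(C)OO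
Why: Sharpless asymmetric epoxidation of an (E)-2-methyl allylic alcohol with the L-(+)-tartrate should give the (2S,3S)-epoxy alcohol, which fixes the later C5 of the oxolane and, through step 5, the bromine-bearing carbon.

Step 4
Reactants: 6 [(2S,3S)-3-(2,2-diethoxyethyl)-2-methyloxiran-2-yl]methanol
Product: 7 (2R,3S)-2-(chloromethyl)-3-(2,2-diethoxyethyl)-2-methyloxirane
Conditions: PPh3, CCl4, NaHCO3, 70 °C
Reagents that add atoms: tetrachloromethane, ClC(Cl)(Cl)Cl
Why: The Appel reaction replaces the primary hydroxyl by chloride under neutral conditions that epoxide and acetal tolerate; no stereocentre is touched (the C2 descriptor changes through priorities only).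

Step 5
Reactants: 7 (2R,3S)-2-(chloromethyl)-3-(2,2-diethoxyethyl)-2-methyloxirane
Product: 8 (2S,3S)-2-bromo-1-chloro-5,5-diethoxy-2-methylpentan-3-ol
Conditions: HBr (1.05 equiv, titrated solution in Et2O), Et2O, −40 °C; aq. NaHCO3
Reagents that add atoms: hydrogen bromide, Br
Why: Markovnikov (borderline SN2) opening of the protonated trisubstituted epoxide by bromide at the tertiary carbon with inversion should give the anti bromohydrin, so the tertiary C–Br centre (S) follows from the epoxide while the carbinol keeps its configuration; one equivalent of anhydrous acid at low temperature should be consumed by the epoxide before the acetal exchanges.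

Step 6
Reactants: 8 (2S,3S)-2-bromo-1-chloro-5,5-diethoxy-2-methylpentan-3-ol
Product: 11 (3S,4S)-4-bromo-5-chloro-4-methyl-3-(triethylsilyloxy)pentanal, via silyl ether acetal 9 (not isolated), via collidinium salt 10 (not isolated)
Conditions: Et3SiOTf (3 equiv), 2,4,6-collidine, CH2Cl2, 0 °C; then H2O, 0 °C to rt
Reagents that add atoms: triethylsilyl trifluoromethanesulfonate, CC[Si](CC)(CC)OS(=O)(=O)C(F)(F)F; water, O
Why: The silyl triflate with the hindered pyridine first silylates the secondary hydroxyl and then turns the diethyl acetal into a pyridinium N,O-acetal salt that water hydrolyses (silyl triflate/pyridine acetal cleavage), so the aldehyde never coexists with a free β-hydroxyl and no aqueous acid or base reaches the bromohydrin.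

Step 7
Reactants: 11 (3S,4S)-4-bromo-5-chloro-4-methyl-3-(triethylsilyloxy)pentanal; 12 (4S)-4-benzyl-3-propanoyl-1,3-oxazolidin-2-one
Product: 15 (4S)-4-benzyl-3-[(2S,3R,5S,6S)-6-bromo-7-chloro-3-hydroxy-2,6-dimethyl-5-(triethylsilyloxy)heptanoyl]-1,3-oxazolidin-2-one, via boron enolate 13 (not isolated), via boron aldolate 14 (not isolated)
Conditions: 12, Bu2BOTf, iPr2NEt, CH2Cl2, −78 to 0 °C; 11, −78 to 0 °C; aq. NaH2PO4/Na2HPO4 (pH 7), MeOH, H2O2, 0 °C
Reagents that add atoms: none
Why: Evans syn-aldol: the (Z)-boron enolate adds through a closed chair transition state on the face away from the benzyl group, which sets the carbinol carbon as R (the later C3 oxygen) under auxiliary control; the α-methyl centre is erased in step 11.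

Step 8
Reactants: 15 (4S)-4-benzyl-3-[(2S,3R,5S,6S)-6-bromo-7-chloro-3-hydroxy-2,6-dimethyl-5-(triethylsilyloxy)heptanoyl]-1,3-oxazolidin-2-one
Product: 16 (4S)-4-benzyl-3-[(2S,3R,5S,6S)-6-bromo-7-chloro-2,6-dimethyl-5-(triethylsilyloxy)-3-(triisopropylsilyloxy)heptanoyl]-1,3-oxazolidin-2-one
Conditions: iPr3SiOTf, 2,6-lutidine, CH2Cl2, 0 °C to rt
Reagents that add atoms: triisopropylsilyl trifluoromethanesulfonate, CC(C)[Si](C(C)C)(C(C)C)OS(=O)(=O)C(F)(F)F
Why: Standard silylation of a β-hydroxy imide; the triisopropylsilyl group is chosen because it must outlast the triethylsilyl ether in step 9, resist the acid set free in step 12 and shield one face of the enol ether there.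

Step 9
Reactants: 16 (4S)-4-benzyl-3-[(2S,3R,5S,6S)-6-bromo-7-chloro-2,6-dimethyl-5-(triethylsilyloxy)-3-(triisopropylsilyloxy)heptanoyl]-1,3-oxazolidin-2-one
Product: 18 (3S,4R,6S)-6-[(2S)-2-bromo-1-chloropropan-2-yl]-3-methyl-4-(triisopropylsilyloxy)oxan-2-one, via hydroxy imide 17 (not isolated)
Conditions: HF·pyridine, pyridine, THF, 0 °C to rt; then camphorsulfonic acid (cat.), CH2Cl2, rt
Reagents that add atoms: none
Why: HF·pyridine cleaves the triethylsilyl ether far faster than the triisopropylsilyl ether, and the freed δ-hydroxyl acylates itself on the activated imide carbonyl (acid-catalysed lactonisation, six-membered) with release of the auxiliary; no base is present that could close the bromohydrin to an epoxide.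

Step 10
Reactants: 18 (3S,4R,6S)-6-[(2S)-2-bromo-1-chloropropan-2-yl]-3-methyl-4-(triisopropylsilyloxy)oxan-2-one
Product: 19 (3S,4R,6S)-6-[(2S)-2-bromo-1-chloropropan-2-yl]-3-methyl-4-(triisopropylsilyloxy)oxan-2-ol (both anomers)
Conditions: iBu2AlH, CH2Cl2, −78 °C; aq. KNaC4H4O6
Reagents that add atoms: none
Why: Reduction of a δ-lactone by one hydride at −78 °C stops at the tetrahedral aluminate and gives the lactol on work-up, conditions under which the tertiary bromide should not be reduced.

Step 11
Reactants: 19 (3S,4R,6S)-6-[(2S)-2-bromo-1-chloropropan-2-yl]-3-methyl-4-(triisopropylsilyloxy)oxan-2-ol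
Product: 21 (2S,4R)-2-[(2S)-2-bromo-1-chloropropan-2-yl]-5-methyl-4-(triisopropylsilyloxy)-3,4-dihydro-2H-pyran, via lactol mesylate 20 (not isolated)
Conditions: MsCl, Et3N, CH2Cl2, −40 °C to reflux
Reagents that add atoms: none
Why: Mesylation of the lactol and amine-induced elimination through the ring oxocarbenium ion (the standard glycal synthesis from 2-deoxy lactols) removes the only β-hydrogen, at the methyl-bearing carbon, and gives the trisubstituted enol ether.

Step 12
Reactants: 21 (2S,4R)-2-[(2S)-2-bromo-1-chloropropan-2-yl]-5-methyl-4-(triisopropylsilyloxy)-3,4-dihydro-2H-pyran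
Product: 23 (2R,3R,5S)-5-[(2S)-2-bromo-1-chloropropan-2-yl]-2-(dimethoxymethyl)-2-methyl-3-(triisopropylsilyloxy)oxolane, via β-iodanyl acetal 22 (not isolated)
Conditions: PhI(OH)OTs (1.1 equiv), MeOH, 3 Å molecular sieves, −30 to 0 °C
Reagents that add atoms: methanol, CO
Why: The enol ether (pyran C5=C6) attacks the electrophilic trivalent iodine at the methyl-bearing C5 from the face anti to the pseudo-axial C4 silyloxy group, which is also the stereoelectronically preferred axial approach on the half-chair with the C2 side chain pseudo-equatorial, and methanol caps the C6 oxocarbenium ion to give 22. The ring oxygen then moves from C6 to C5 as iodobenzene leaves, with inversion at C5, and methanol traps the exocyclic oxocarbenium ion as the dimethyl acetal; the closest known reaction type is the hypervalent-iodine (or thallium trinitrate) ring contraction of glycals and 3,4-dihydro-2H-pyrans to 2-(dialkoxymethyl)oxolanes. The oxolane therefore closes by a 1,2-shift of the ring oxygen through a bridged oxonium ion, an intramolecular SN2 displacement at the tertiary carbon by an atom already in the ring, and not by cyclisation of a free hydroxyl. The one new stereocentre, the quaternary oxolane C2, is controlled by the face of iodination: iodine anti to the C4 oxygen followed by inversion puts the acetal carbon trans to the silyloxy group and cis to the C5 side chain, and the methyl group makes the carbon tertiary so that the iodane leaves readily. The step needs face selectivity, secured by the bulky silyl ether held pseudo-axial by A(1,2) strain with the vinylic methyl, and it needs the C5–I bond antiperiplanar to the C6–O1 bond, which the first-formed chair (C–I axial) does not offer. The ring of 22 must twist before the shift, a change eased by the syn-diaxial clash of silyloxy and methoxy groups and by the axial iodanyl group in that chair; methoxy migration and acid-catalysed addition of methanol are the competing paths.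

Step 13
Reactants: 23 (2R,3R,5S)-5-[(2S)-2-bromo-1-chloropropan-2-yl]-2-(dimethoxymethyl)-2-methyl-3-(triisopropylsilyloxy)oxolane
Product: 24 (2R,3R,5S)-5-[(2S)-2-bromo-1-chloropropan-2-yl]-2-(dimethoxymethyl)-2-methyloxolan-3-ol
Conditions: HF·pyridine, pyridine, THF, 0 °C to rt
Reagents that add atoms: none
Why: Fluoride-driven Si–O cleavage; the buffered, anhydrous reagent is not basic enough to eliminate the tertiary bromide and not wet enough to hydrolyse the dimethyl acetal.

Step 14
Reactants: 24 (2R,3R,5S)-5-[(2S)-2-bromo-1-chloropropan-2-yl]-2-(dimethoxymethyl)-2-methyloxolan-3-ol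
Product: 26 (2S,3S,5S)-5-[(2S)-2-bromo-1-chloropropan-2-yl]-3-chloro-2-(dimethoxymethyl)-2-methyloxolane, via triflate 25 (not isolated)
Conditions: Tf2O, pyridine, CH2Cl2, −30 °C; then Bu4NCl, MeCN, 0 °C to rt
Reagents that add atoms: tetrabutylammonium chloride, CCCC[N+](CCCC)(CCCC)CCCC.[Cl-]
Why: Triflation and SN2 displacement by chloride invert C3, as in the deoxyhalogenation of carbohydrate hydroxyls next to fully substituted oxygenated carbons; the β-oxygens retard ionisation and the only C2 substituent antiperiplanar to the leaving group is the poorly migrating dimethoxymethyl carbon, so chlorine should enter cis to the acetal carbon and the C5 side chain.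

Step 15
Reactants: 26 (2S,3S,5S)-5-[(2S)-2-bromo-1-chloropropan-2-yl]-3-chloro-2-(dimethoxymethyl)-2-methyloxolane
Product: 27 (2S,3S,5S)-5-[(2S)-2-bromo-1-chloropropan-2-yl]-3-chloro-2-methyloxolane-2-carbaldehyde
Conditions: CF3CO2H–H2O (9:1), CH2Cl2, 0 °C to rt
Reagents that add atoms: water, O
Why: Acid hydrolysis of the dimethyl acetal frees an aldehyde whose α-carbon is quaternary, so it can neither epimerise nor eliminate, while both alkyl halides are deactivated towards solvolysis by neighbouring heteroatoms.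

Step 16
Reactants: 27 (2S,3S,5S)-5-[(2S)-2-bromo-1-chloropropan-2-yl]-3-chloro-2-methyloxolane-2-carbaldehyde
Product: 28 (2S,3S,5S)-5-[(2S)-2-bromo-1-chloropropan-2-yl]-2-[(E)-2-bromoethenyl]-3-chloro-2-methyloxolane
Conditions: CHBr3, CrBr2 (from CrBr3 and LiAlH4), THF, 0 °C to rt
Reagents that add atoms: bromoform, BrC(Br)Br
Why: Takai olefination: the geminal dichromium species from bromoform adds to the aldehyde and eliminates to the (E)-vinyl bromide, a preference that is strongest for hindered aldehydes; CrBr2 instead of the chloride avoids halogen exchange to a vinyl chloride, and bromoform is reduced much faster than unactivated alkyl halides.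

Compound list
1 | 3,3-diethoxypropan-1-ol | CCOC(CCO)OCC | starting material
2 | ethyl 2-(triphenylphosphoranylidene)propanoate | CCOC(=O)C(C)=P(c1ccccc1)(c1ccccc1)c1ccccc1 | starting material
3 | 3,3-diethoxypropanal | CCOC(CC=O)OCC | intermediate
4 | ethyl (2E)-5,5-diethoxy-2-methylpent-2-enoate | CCOC(=O)/C(C)=C/CC(OCC)OCC | intermediate
5 | (2E)-5,5-diethoxy-2-methylpent-2-en-1-ol | OC/C(C)=C/CC(OCC)OCC | intermediate
6 | [(2S,3S)-3-(2,2-diethoxyethyl)-2-methyloxiran-2-yl]methanol | OC[C@]1(C)O[C@H]1CC(OCC)OCC | intermediate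
7 | (2R,3S)-2-(chloromethyl)-3-(2,2-diethoxyethyl)-2-methyloxirane | ClC[C@]1(C)O[C@H]1CC(OCC)OCC | intermediate
8 | (2S,3S)-2-bromo-1-chloro-5,5-diethoxy-2-methylpentan-3-ol | C[C@@](Br)(CCl)[C@@H](O)CC(OCC)OCC | intermediate
9 | {[(2S,3S)-2-bromo-1-chloro-5,5-diethoxy-2-methylpentan-3-yl]oxy}triethylsilane | C[C@@](Br)(CCl)[C@@H](O[Si](CC)(CC)CC)CC(OCC)OCC | intermediate
10 | 1-[(3S,4S)-4-bromo-5-chloro-1-ethoxy-4-methyl-3-(triethylsilyloxy)pentyl]-2,4,6-trimethylpyridin-1-ium trifluoromethanesulfonate (either configuration at C1 of the pentyl chain) | C[C@@](Br)(CCl)[C@@H](O[Si](CC)(CC)CC)CC(OCC)[n+]1c(C)cc(C)cc1C.[O-]S(=O)(=O)C(F)(F)F | intermediate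
11 | (3S,4S)-4-bromo-5-chloro-4-methyl-3-(triethylsilyloxy)pentanal | C[C@@](Br)(CCl)[C@@H](O[Si](CC)(CC)CC)CC=O | intermediate
12 | (4S)-4-benzyl-3-propanoyl-1,3-oxazolidin-2-one | CCC(=O)N1[C@@H](Cc2ccccc2)COC1=O | starting material
13 | dibutyl{[(1Z)-1-[(4S)-4-benzyl-2-oxo-1,3-oxazolidin-3-yl]prop-1-en-1-yl]oxy}borane | C/C=C(\OB(CCCC)CCCC)N1[C@@H](Cc2ccccc2)COC1=O | intermediate
14 | (4S)-4-benzyl-3-[(2S,3R,5S,6S)-6-bromo-7-chloro-3-(dibutylboranyloxy)-2,6-dimethyl-5-(triethylsilyloxy)heptanoyl]-1,3-oxazolidin-2-one | C[C@@](Br)(CCl)[C@@H](O[Si](CC)(CC)CC)C[C@@H](OB(CCCC)CCCC)[C@H](C)C(=O)N1[C@@H](Cc2ccccc2)COC1=O | intermediate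
15 | (4S)-4-benzyl-3-[(2S,3R,5S,6S)-6-bromo-7-chloro-3-hydroxy-2,6-dimethyl-5-(triethylsilyloxy)heptanoyl]-1,3-oxazolidin-2-one | C[C@@](Br)(CCl)[C@@H](O[Si](CC)(CC)CC)C[C@@H](O)[C@H](C)C(=O)N1[C@@H](Cc2ccccc2)COC1=O | intermediate
16 | (4S)-4-benzyl-3-[(2S,3R,5S,6S)-6-bromo-7-chloro-2,6-dimethyl-5-(triethylsilyloxy)-3-(triisopropylsilyloxy)heptanoyl]-1,3-oxazolidin-2-one | C[C@@](Br)(CCl)[C@@H](O[Si](CC)(CC)CC)C[C@@H](O[Si](C(C)C)(C(C)C)C(C)C)[C@H](C)C(=O)N1[C@@H](Cc2ccccc2)COC1=O | intermediate
17 | (4S)-4-benzyl-3-[(2S,3R,5S,6S)-6-bromo-7-chloro-5-hydroxy-2,6-dimethyl-3-(triisopropylsilyloxy)heptanoyl]-1,3-oxazolidin-2-one | C[C@@](Br)(CCl)[C@@H](O)C[C@@H](O[Si](C(C)C)(C(C)C)C(C)C)[C@H](C)C(=O)N1[C@@H](Cc2ccccc2)COC1=O | intermediate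
18 | (3S,4R,6S)-6-[(2S)-2-bromo-1-chloropropan-2-yl]-3-methyl-4-(triisopropylsilyloxy)oxan-2-one | C[C@@](Br)(CCl)[C@@H]1C[C@@H](O[Si](C(C)C)(C(C)C)C(C)C)[C@H](C)C(=O)O1 | intermediate
19 | (3S,4R,6S)-6-[(2S)-2-bromo-1-chloropropan-2-yl]-3-methyl-4-(triisopropylsilyloxy)oxan-2-ol (both anomers) | C[C@@](Br)(CCl)[C@@H]1C[C@@H](O[Si](C(C)C)(C(C)C)C(C)C)[C@H](C)C(O)O1 | intermediate
20 | (3S,4R,6S)-6-[(2S)-2-bromo-1-chloropropan-2-yl]-3-methyl-4-(triisopropylsilyloxy)oxan-2-yl methanesulfonate | C[C@@](Br)(CCl)[C@@H]1C[C@@H](O[Si](C(C)C)(C(C)C)C(C)C)[C@H](C)C(OS(C)(=O)=O)O1 | intermediate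
21 | (2S,4R)-2-[(2S)-2-bromo-1-chloropropan-2-yl]-5-methyl-4-(triisopropylsilyloxy)-3,4-dihydro-2H-pyran | C[C@@](Br)(CCl)[C@@H]1C[C@@H](O[Si](C(C)C)(C(C)C)C(C)C)C(C)=CO1 | intermediate
22 | [(3S,4R,6S)-6-[(2S)-2-bromo-1-chloropropan-2-yl]-2-methoxy-3-methyl-4-(triisopropylsilyloxy)oxan-3-yl](phenyl)-λ3-iodanyl 4-methylbenzenesulfonate (iodine trans to the 4-silyloxy group; either configuration at C2) | C[C@@](Br)(CCl)[C@@H]1C[C@@H](O[Si](C(C)C)(C(C)C)C(C)C)[C@](C)(I(c2ccccc2)OS(=O)(=O)c2ccc(C)cc2)C(OC)O1 | intermediate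
23 | (2R,3R,5S)-5-[(2S)-2-bromo-1-chloropropan-2-yl]-2-(dimethoxymethyl)-2-methyl-3-(triisopropylsilyloxy)oxolane | C[C@@](Br)(CCl)[C@@H]1C[C@@H](O[Si](C(C)C)(C(C)C)C(C)C)[C@](C)(C(OC)OC)O1 | intermediate
24 | (2R,3R,5S)-5-[(2S)-2-bromo-1-chloropropan-2-yl]-2-(dimethoxymethyl)-2-methyloxolan-3-ol | C[C@@](Br)(CCl)[C@@H]1C[C@@H](O)[C@](C)(C(OC)OC)O1 | intermediate
25 | (2R,3R,5S)-5-[(2S)-2-bromo-1-chloropropan-2-yl]-2-(dimethoxymethyl)-2-methyloxolan-3-yl trifluoromethanesulfonate | C[C@@](Br)(CCl)[C@@H]1C[C@@H](OS(=O)(=O)C(F)(F)F)[C@](C)(C(OC)OC)O1 | intermediate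
26 | (2S,3S,5S)-5-[(2S)-2-bromo-1-chloropropan-2-yl]-3-chloro-2-(dimethoxymethyl)-2-methyloxolane | C[C@@](Br)(CCl)[C@@H]1C[C@H](Cl)[C@](C)(C(OC)OC)O1 | intermediate
27 | (2S,3S,5S)-5-[(2S)-2-bromo-1-chloropropan-2-yl]-3-chloro-2-methyloxolane-2-carbaldehyde | C[C@@](Br)(CCl)[C@@H]1C[C@H](Cl)[C@](C)(C=O)O1 | intermediate
28 | (2S,3S,5S)-5-[(2S)-2-bromo-1-chloropropan-2-yl]-2-[(E)-2-bromoethenyl]-3-chloro-2-methyloxolane | C[C@@](Br)(CCl)[C@@H]1C[C@H](Cl)[C@](C)(/C=C/Br)O1 | target

Total step count: 16. Longest linear sequence: 16 steps (1 to 28); 2 and 12 enter in steps 1 and 7.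

Steps most likely to fail

Step 12 (key step). What may go wrong: iodination anti to the silyloxy group leaves the C–I bond axial in the chair that keeps the side chain equatorial, so the oxygen shift has to wait for a ring twist. In the meantime the antiperiplanar methoxy group may migrate instead (net 1,2-dimethoxylation), the tertiary iodane may ionise with loss of stereocontrol, or the sulfonic acid set free may add methanol across the enol ether or loosen the silyl ether. Fallback: it sets out from 21 and separates addition from activation. N-Iodosuccinimide in methanol at −40 °C (neutral trans-iodoalkoxylation of a glycal) should give the storable tertiary iodide (2S,3S,4R,6S)-6-[(2S)-2-bromo-1-chloropropan-2-yl]-3-iodo-2-methoxy-3-methyl-4-(triisopropylsilyloxy)oxane F1, whose configuration and conformation can be checked. Oxidation of its C–I bond with mCPBA in methanol over NaHCO3 then turns iodine into a leaving group without strong acid (oxidative deiodination of alkyl iodides, a known trigger for 1,2-shifts in 2-alkoxyalkyl iodides). The same oxygen shift should follow and the route is rejoined at 23.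

Step 14. What may go wrong: backside attack of chloride at C3, next to the quaternary C2 and on the face that carries the dimethoxymethyl group and the C5 side chain, may be so slow that E2 loss of the triflate towards C4 or neighbouring-group participation overtakes substitution. Fallback: it sets out from 23 and postpones the substitution until the bulky acetal has become the flat bromovinyl group. Hydrolysis of 23 (CF3CO2H–H2O, CH2Cl2) should give (2R,3R,5S)-5-[(2S)-2-bromo-1-chloropropan-2-yl]-2-methyl-3-(triisopropylsilyloxy)oxolane-2-carbaldehyde F2. The Takai conditions of step 16 then give (2S,3R,5S)-5-[(2S)-2-bromo-1-chloropropan-2-yl]-2-[(E)-2-bromoethenyl]-2-methyl-3-(triisopropylsilyloxy)oxolane F3, and HF·pyridine frees (2S,3R,5S)-5-[(2S)-2-bromo-1-chloropropan-2-yl]-2-[(E)-2-bromoethenyl]-2-methyloxolan-3-ol F4. This alcohol is chlorinated with inversion by 1-chloro-N,N,2-trimethylprop-1-en-1-amine in CH2Cl2 (neutral deoxychlorination through an alkoxyiminium chloride), which arrives directly at the target 28.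

Step 16. What may go wrong: the hindered aldehyde reacts slowly, so excess divalent chromium may reduce the tertiary C–Br bond of the vicinal bromochloride (reductive elimination to an alkene) before olefination is complete, or the E/Z ratio may erode. Fallback: it sets out from 27 and builds the vinyl bromide without a reducing metal. Seyferth–Gilbert homologation with dimethyl (1-diazo-2-oxopropyl)phosphonate and K2CO3 in methanol should give the alkyne (2S,3S,5S)-5-[(2S)-2-bromo-1-chloropropan-2-yl]-3-chloro-2-ethynyl-2-methyloxolane F5. syn-Hydrozirconation with Cp2Zr(H)Cl in THF gives the alkenylzirconium compound chlorobis(cyclopentadienyl){(E)-2-[(2S,3S,5S)-5-[(2S)-2-bromo-1-chloropropan-2-yl]-3-chloro-2-methyloxolan-2-yl]ethenyl}zirconium F6. N-Bromosuccinimide cleaves its C–Zr bond with retention to the (E)-vinyl bromide, the target 28.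

Further compounds
F1 | step 12 | (2S,3S,4R,6S)-6-[(2S)-2-bromo-1-chloropropan-2-yl]-3-iodo-2-methoxy-3-methyl-4-(triisopropylsilyloxy)oxane | C[C@@](Br)(CCl)[C@@H]1C[C@@H](O[Si](C(C)C)(C(C)C)C(C)C)[C@](C)(I)[C@@H](OC)O1
F2 | step 14 | (2R,3R,5S)-5-[(2S)-2-bromo-1-chloropropan-2-yl]-2-methyl-3-(triisopropylsilyloxy)oxolane-2-carbaldehyde | C[C@@](Br)(CCl)[C@@H]1C[C@@H](O[Si](C(C)C)(C(C)C)C(C)C)[C@](C)(C=O)O1
F3 | step 14 | (2S,3R,5S)-5-[(2S)-2-bromo-1-chloropropan-2-yl]-2-[(E)-2-bromoethenyl]-2-methyl-3-(triisopropylsilyloxy)oxolane | C[C@@](Br)(CCl)[C@@H]1C[C@@H](O[Si](C(C)C)(C(C)C)C(C)C)[C@](C)(/C=C/Br)O1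
F4 | step 14 | (2S,3R,5S)-5-[(2S)-2-bromo-1-chloropropan-2-yl]-2-[(E)-2-bromoethenyl]-2-methyloxolan-3-ol | C[C@@](Br)(CCl)[C@@H]1C[C@@H](O)[C@](C)(/C=C/Br)O1
F5 | step 16 | (2S,3S,5S)-5-[(2S)-2-bromo-1-chloropropan-2-yl]-3-chloro-2-ethynyl-2-methyloxolane | C[C@@](Br)(CCl)[C@@H]1C[C@H](Cl)[C@](C)(C#C)O1
F6 | step 16 | chlorobis(cyclopentadienyl){(E)-2-[(2S,3S,5S)-5-[(2S)-2-bromo-1-chloropropan-2-yl]-3-chloro-2-methyloxolan-2-yl]ethenyl}zirconium (cyclopentadienyl rings drawn σ-bonded) | C[C@@](Br)(CCl)[C@@H]1C[C@H](Cl)[C@](C)(/C=C/[Zr](Cl)(C2C=CC=C2)C2C=CC=C2)O1
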